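The runs were generated by integration with constants of no real substance, noise included.

At 30.0 d, the time you read the flask, larch and oak keep 2% and 1% of their substrate, so the question is how the intermediate was shared out.

| setting | larch | oak | flask |
|---|---|---|---|
| substrate | 0.16 M (in portions, 3) | 0.16 M (in portions, 3) | 0.16 M (in portions, 3) |
| second nucleophile | 0.27 M | 0.42 M | 0.192 M |
| gas | 28 mM (held) | 28 mM (held) | 28 mM (held) |
| remark | run made earlier; portions every 3.0 h | run made earlier; portions every 3.0 h | the portions of substrate follow each other after 3.0 h, the first at the start |
| time |  |  | 30 d |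

| run | time / d | other capture product / % | intermediate / % | isomer of the product / % | substrate / % | target / % |
|---|---|---|---|---|---|---|
| larch | 2.50 | 29 | 3 | 1 | 69 | 3 |
| larch | 8.00 | 61 | 0 | 7 | 30 | 3 |
| larch | 12.0 | 73 | 0 | 7 | 17 | 5 |
| larch | 20.0 | 82 | 2 | 11 | 5 | 6 |
| larch | 30.0 | 86 | 0 | 6 | 2 | 5 |
| larch | 40.0 | 86 | 0 | 8 | 0 | 6 |
| oak | 2.50 | 27 | 0 | 0 | 69 | 1 |
| oak | 8.00 | 65 | 1 | 3 | 30 | 5 |
| oak | 12.0 | 77 | 0 | 8 | 19 | 4 |
| oak | 20.0 | 90 | 1 | 6 | 5 | 4 |
| oak | 30.0 | 91 | 1 | 5 | 1 | 4 |
| oak | 40.0 | 94 | 0 | 5 | 0 | 3 |

(each reading ± 1.5 percentage points)

1. where most of what was charged as substrate, at 30 d is found (intermediate / substrate / target / isomer of the product / other capture product)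
2. the largest share itself, whichever of these holds it, in percent of the substrate charged

- at the start none of first nucleophile is dissolved
- the numbers in the tables scatter by 1.5 percentage points (one standard deviation)
- candidate steps: substrate -> intermediate; first nucleophile + intermediate -> target; second nucleophile + intermediate -> other capture product; target <-> isomer of the product; 2 first nucleophile -> self-condensation product; gas <-> first nucleophile

Count in fractions of the substrate charge. Let n be the charge of second nucleophile and L the leak, what ends as target or isomer of the product; then, with substrate at 0% as larch and oak read at 40.0 d, r, n minus one plus L, is the second nucleophile left. If the held gas keeps first nucleophile steady, as I assume, L = g ln(n/r) with a single number g. Larch has n = 1.69 and L = 14.0% at 40.0 d, which reads g = 0.196. Oak has n = 2.62 and L = 8.00%, which reads 0.185, so one number serves both runs. Their mean, 0.191, reads as the second nucleophile at which both captures run level, the leak number, a selectivity factor counted in charges.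

The flask has n = 1.20. Start L at g, put it back repeatedly, and it settles near 0.208. Taking off the substrate that larch and oak still keep at that time, I expect the flask's other capture product at 77.7%.

The forecast says other capture product at 79%, between 74% and 83%: “other capture product clearly dominates”.

The flask gives other capture product at 77.9%.

    substrate → intermediate (k = 1.07 × 10⁻⁴ min⁻¹)
    first nucleophile + intermediate → target (k = 0.162 L mol⁻¹ min⁻¹)
    second nucleophile + intermediate → other capture product (k = 0.137 L mol⁻¹ min⁻¹)
    target ⇌ isomer of the product (K = 1.72, k = 4.95 × 10⁻⁴ min⁻¹)
    2 first nucleophile → self-condensation product (k = 0.00750 L mol⁻¹ min⁻¹)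
    gas ⇌ first nucleophile, rate k6*(csat - [first nucleophile]) (kL = 0.0155 min⁻¹)

At 13.5 d the flask's intermediate goes to other capture product 2.5 times as fast as to target. That ratio reckons as the second nucleophile left over g, and at 30.0 d, with 35% of its charge left in the flask, it comes to 2.20. Now take a neighbour, the same recipe but with 0.048 M of second nucleophile, n = 0.300. The leak is then close to one minus n, so 2.56% of its charge should stay, and that flask keeps 3.00%. Other capture product reckons to 29.2% and stands at 29.1%, while isomer of the product holds most, at 44.1%.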